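**Plan**

1. Retrosynthesis: after global deprotection, ring C of the upper flavan is cut at O1–C2 and C4a–C4 (a pyrogallol monophenol plus a three-carbon 1,3-dielectrophile). Next the bond from upper C4 to C6 of the lower ring A is cut (aryllithium plus cis-epoxy aldehyde).
2. Forward order: the lower ring C is built first (chromone, flavanone, flav-3-ene, cis-diol acetonide). The three-carbon chain is then joined at C6 of the lower ring A. The upper ring C is closed last in a one-flask formal [3+3] annulation, and two deprotections finish the route.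
3. Enabling feature: upper C4 is a doubly benzylic methine bound to C6 of the lower ring A, ortho to O7 and para to O1 of that ring, so it ionises easily. Upper C2 is a para-oxybenzylic epoxide carbon open to SN2 attack. The upper ring A offers O1 and the adjacent C4a (para to O7) as an O,C-dinucleophile.
4. Stereochemistry: lower C2 comes from a ligand-controlled Pd conjugate addition, and lower C3 and C4 from OsO4 attack anti to the 2-aryl group. Upper C3 and C2 come from an enantioselective epoxidation of a Z-cinnamate (C2 by inversion). Upper C4 is set in the ring closure (aryl trans to the 3-OH).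

Key step: step 14

Remark on the chemistry: the facial sense of the (S)-t-BuPyOx/Pd(OCOCF3)2 addition and of the (S,S)-(salen)MnCl epoxidation is assumed from the usual models for cyclic enones and cis-cinnamates; if the first batch shows the opposite sense, the other enantiomer of ligand or catalyst is used.

**Route**

Step 1
Reactants: 1 pyrogallol
Product: 2 2,2-diphenyl-1,3-benzodioxol-4-ol
Conditions: Ph2CCl2, neat, 170 °C
Reagents that add atoms: dichlorodiphenylmethane, ClC(Cl)(c1ccccc1)c1ccccc1
Why: Thermal diphenylmethylene ketal formation on a vicinal diol leaves one phenol free, and either pair of adjacent hydroxyls gives the same compound, so there is no regiochemical issue.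

Step 2
Reactants: 3 1-(2,3,4-trihydroxyphenyl)ethanone (gallacetophenone)
Product: 4 1-[3,4-bis(benzyloxy)-2-hydroxyphenyl]ethanone
Conditions: BnBr (2.1 equiv), K2CO3, DMF, rt to 50 °C
Reagents that add atoms: benzyl bromide, BrCc1ccccc1
Why: Williamson etherification should be selective for the 3- and 4-hydroxyls because the 2-hydroxyl is hydrogen-bonded to the acetyl carbonyl and is the least nucleophilic.

Step 3
Reactants: 4 1-[3,4-bis(benzyloxy)-2-hydroxyphenyl]ethanone
Product: 5 1-[3,4-bis(benzyloxy)-5-bromo-2-hydroxyphenyl]ethanone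
Conditions: NBS, MeCN, 0 °C
Reagents that add atoms: N-bromosuccinimide, O=C1CCC(=O)N1Br
Why: Electrophilic aromatic bromination should go to the only carbon para to the free phenol and ortho to a benzyloxy group, which becomes C6 of the lower flavan.

Step 4
Reactants: 5 1-[3,4-bis(benzyloxy)-5-bromo-2-hydroxyphenyl]ethanone
Product: 7 7,8-bis(benzyloxy)-6-bromo-4H-chromen-4-one, via enaminone 6 (not isolated)
Conditions: Me2NCH(OMe)2, toluene, 100 °C; then HCl, CH2Cl2, 40 °C
Reagents that add atoms: N,N-dimethylformamide dimethyl acetal, COC(OC)N(C)C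
Why: Enaminone formation followed by acid-promoted addition–elimination of the phenol (enaminone chromone synthesis) closes the pyranone ring and supplies the future C2.

Step 5
Reactants: 7 7,8-bis(benzyloxy)-6-bromo-4H-chromen-4-one; 8 [4-(benzyloxy)phenyl]boronic acid
Product: 9 (2R)-7,8-bis(benzyloxy)-2-[4-(benzyloxy)phenyl]-6-bromo-2,3-dihydro-4H-chromen-4-one
Conditions: Pd(OCOCF3)2 (5 mol %), (S)-t-BuPyOx (6 mol %), NH4PF6 (30 mol %), H2O (5 equiv), ClCH2CH2Cl, 60 °C
Reagents that add atoms: none
Why: Palladium-catalysed asymmetric conjugate addition of an arylboronic acid to a chromone sets C2 under control of the pyridine-oxazoline ligand, and the divalent palladium cycle should leave the aryl bromide untouched.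

Step 6
Reactants: 9 (2R)-flavanone
Product: 10 (2R,4R)-7,8-bis(benzyloxy)-2-[4-(benzyloxy)phenyl]-6-bromo-3,4-dihydro-2H-chromen-4-ol
Conditions: NaBH4, MeOH/THF, 0 °C
Reagents that add atoms: none
Why: Hydride reduction of the flavanone should give mainly the 2,4-cis alcohol by axial attack, and any trans epimer is carried on because C4 is flattened in the next step.

Step 7
Reactants: 10 (2R,4R)-flavan-4-ol
Product: 11 (2R)-7,8-bis(benzyloxy)-2-[4-(benzyloxy)phenyl]-6-bromo-2H-chromene
Conditions: MsCl, Et3N, CH2Cl2, 0 °C to 40 °C, in the dark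
Reagents that add atoms: none
Why: Mesylation of the strongly activated benzylic alcohol and base-induced elimination (E1-type dehydration) should give the conjugated flav-3-ene under non-acidic conditions that leave the C2–O1 bond, and so C2, intact.

Step 8
Reactants: 11 (2R)-flav-3-ene
Product: 12 (2S,3R,4R)-7,8-bis(benzyloxy)-2-[4-(benzyloxy)phenyl]-6-bromo-3,4-dihydro-2H-chromene-3,4-diol
Conditions: OsO4 (2 mol %), N-methylmorpholine N-oxide, acetone/H2O, rt
Reagents that add atoms: OsO4, O=[Os](=O)(=O)=O (catalytic oxygen carrier); N-methylmorpholine N-oxide, C[N+]1([O-])CCOCC1; water, O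
Why: Upjohn syn-dihydroxylation should occur on the face of the chromene opposite the 2-aryl group, giving the 2,3-trans-3,4-cis diol and so setting C3 and C4 from C2 (the C2 descriptor changes from R to S only through CIP priorities).

Step 9
Reactants: 12 (2S,3R,4R)-diol
Product: 13 3,4-O-isopropylidene acetal (acetonide) of 12
Conditions: Me2C(OMe)2, pyridinium p-toluenesulfonate (cat.), acetone, rt
Reagents that add atoms: 2,2-dimethoxypropane, COC(C)(C)OC
Why: Acid-catalysed transketalisation locks the cis-diol as an acetonide that tolerates the organolithium and basic steps and holds the labile benzylic C4–O bond in a ring.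

Step 10
Reactants: 14 4-(benzyloxy)benzaldehyde
Product: 15 methyl (2Z)-3-[4-(benzyloxy)phenyl]prop-2-enoate
Conditions: (CF3CH2O)2P(O)CH2CO2Me, KN(SiMe3)2, 18-crown-6, THF, −78 °C
Reagents that add atoms: methyl bis(2,2,2-trifluoroethyl)phosphonoacetate, COC(=O)CP(=O)(OCC(F)(F)F)OCC(F)(F)F
Why: Still–Gennari olefination gives the Z-cinnamate under kinetic control.

Step 11
Reactants: 15 methyl (2Z)-3-[4-(benzyloxy)phenyl]prop-2-enoate
Product: 16 methyl (2S,3S)-3-[4-(benzyloxy)phenyl]oxirane-2-carboxylate (cis)
Conditions: (S,S)-(salen)MnCl [(S,S)-N,N'-bis(3,5-di-tert-butylsalicylidene)-1,2-cyclohexanediaminomanganese chloride] (6 mol %), 4-phenylpyridine N-oxide (25 mol %), aq. NaOCl (pH 11.3), CH2Cl2, 4 °C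
Reagents that add atoms: sodium hypochlorite, [Na+].[O-]Cl
Why: Jacobsen–Katsuki epoxidation, which suits cis-disubstituted aryl alkenes such as cis-cinnamates, delivers oxygen to one enantioface under ligand control and gives the cis-glycidate that fixes C3 and, after later inversion, C2 of the upper unit.

Step 12
Reactants: 16 methyl (2S,3S)-glycidate
Product: 17 (2S,3S)-3-[4-(benzyloxy)phenyl]oxirane-2-carbaldehyde (cis)
Conditions: i-Bu2AlH (1.1 equiv), CH2Cl2, −78 °C; aq. KNa tartrate; used crude
Reagents that add atoms: none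
Why: Partial ester reduction at low temperature should stop at the aldehyde because the chelated aluminium hemiacetal survives until work-up, and the oxirane carbons are not epimerised because an oxiranyl enolate is too strained to form.

Step 13
Reactants: 13 acetonide bromide; 17 (2S,3S)-epoxy aldehyde
Product: 20 cis-epoxy methyl ether (13 with Br replaced by CH(OMe)-[cis-3-(4-benzyloxyphenyl)oxiran-2-yl]; epoxide carbons as in 17; both epimers at the methoxy carbon), via aryllithium 18 (not isolated), via lithium alkoxide 19 (not isolated)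
Conditions: n-BuLi, THF, −78 °C; then 17; then MeOTf, −78 to −20 °C
Reagents that add atoms: methyl trifluoromethanesulfonate, COS(=O)(=O)C(F)(F)F
Why: Bromine–lithium exchange and 1,2-addition of the aryllithium to the aldehyde form the bond from upper C4 to lower C6 faster than any epoxide opening, and O-methylation of the alkoxide in the same flask blocks Payne rearrangement and installs the leaving group, while the carbinol configuration need not be controlled because this carbon is ionised in step 14.

Step 14
Reactants: 20 cis-epoxy methyl ether; 2 2,2-diphenyl-1,3-benzodioxol-4-ol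
Product: 22 fully protected biflavanoid (upper unit: 4'-O-benzyl-7,8-O-diphenylmethylene flavan-3-ol bonded at C4 to C6 of the lower tri-O-benzyl flavan-3,4-diol acetonide; all stereocentres as in 24), via aryl ether alcohol 21 (not isolated)
Conditions: 2 (1.1 equiv), Cs2CO3 (10 mol %), MeCN, 70 °C; then dilute, −35 °C, TMSOTf (50 mol %); NaHCO3, MeOH
Reagents that add atoms: none
Why: Proposed new method: a one-flask formal [3+3] annulation of a phenol with a cis-epoxy benzylic ether, in which under catalytic base the phenoxide of 2 opens the epoxide of 20 by SN2 attack at the para-benzyloxybenzylic carbon (the other epoxide carbon is flanked by the bulky, inductively deactivating CH(OMe)Ar group) to give ether 21, and TMSOTf then ionises the benzylic methyl ether to a cation stabilised by the ortho benzyloxy oxygen and the para ring oxygen of the lower ring A, which the tethered arene captures at the only free carbon ortho to the new ether oxygen (para to a dioxole oxygen). The closest known reaction types are the phenoxide opening of 3-arylglycidol derivatives at the benzylic carbon, the Lewis acid-promoted arylation of 4-alkoxyflavans and the cycloalkylation of 3-aryloxy-1-arylpropanols to 4-arylchromans; their merger into one annulation on this substrate class is what is new. Ring C of the upper unit closes in a 6-exo-trig Friedel–Crafts cyclisation onto the cationic carbon (arene π bond endocyclic). C2 is set by inversion at the epoxide carbon and C3 is carried over unchanged from the epoxide; C4 is set in the ring closure, where the bulky lower-unit aryl should take the pseudo-axial position anti to the axial 3-hydroxyl (avoiding peri strain with H5 and a gauche clash with the hydroxyl), the same trans preference seen when 2,3-cis-flavan-4-yl cations capture nucleophiles, and because C4 passes through a planar cation both epimers of 20 converge. The step needs O- and not C-attack on the epoxide (secured by the basic first stage), ring closure ortho and not para to the phenol oxygen (secured because the oxygen is tethered first; the competing indane closure onto ring B is disfavoured since that carbon is meta to its only oxygen), and ionisation of the acyclic methyl ether in preference to the acetonide C–O bond or the new benzylic aryl ether (the methyl ether gives the better stabilised cation and leaves irreversibly, whereas an opened dioxolane can only re-close to the cis-fused ring).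

Step 15
Reactants: 22 fully protected biflavanoid
Product: 23 lower-unit 3,4-diol (22 without the acetonide)
Conditions: AcOH/H2O/THF (3:1:1), 40 °C
Reagents that add atoms: none
Why: Mild aqueous acid should hydrolyse the acetonide by acetal C–O cleavage (ketal hydrolysis), which is much faster than ionisation at the benzylic C4 of the lower unit, so the diol configuration is kept.

Step 16
Reactants: 23 lower-unit 3,4-diol
Product: 24 (2R,3R,4S)-2-(4-hydroxyphenyl)-4-[(2S,3R,4R)-3,4,7,8-tetrahydroxy-2-(4-hydroxyphenyl)-3,4-dihydro-2H-chromen-6-yl]-3,4-dihydro-2H-chromene-3,7,8-triol (CNP0391561.9)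
Conditions: H2 (1 atm), Pd(OH)2/C, THF/MeOH, rt; work-up under argon
Reagents that add atoms: none
Why: Catalytic hydrogenolysis should cleave the four benzyl aryl ethers and the diphenylmethylene ketal in one neutral operation, these bonds being reduced far faster than the secondary benzylic alcohol and the ring C–O bonds.

**Compound list**

1 | pyrogallol | Oc1cccc(O)c1O | starting material
2 | 2,2-diphenyl-1,3-benzodioxol-4-ol | Oc1cccc2OC(c3ccccc3)(c3ccccc3)Oc12 | intermediate
3 | 1-(2,3,4-trihydroxyphenyl)ethanone | CC(=O)c1ccc(O)c(O)c1O | starting material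
4 | 1-[3,4-bis(benzyloxy)-2-hydroxyphenyl]ethanone | CC(=O)c1ccc(OCc2ccccc2)c(OCc2ccccc2)c1O | intermediate
5 | 1-[3,4-bis(benzyloxy)-5-bromo-2-hydroxyphenyl]ethanone | CC(=O)c1cc(Br)c(OCc2ccccc2)c(OCc2ccccc2)c1O | intermediate
6 | (E)-1-[3,4-bis(benzyloxy)-5-bromo-2-hydroxyphenyl]-3-(dimethylamino)prop-2-en-1-one | CN(C)/C=C/C(=O)c1cc(Br)c(OCc2ccccc2)c(OCc2ccccc2)c1O | intermediate
7 | 7,8-bis(benzyloxy)-6-bromo-4H-chromen-4-one | O=c1ccoc2c(OCc3ccccc3)c(OCc3ccccc3)c(Br)cc12 | intermediate
8 | [4-(benzyloxy)phenyl]boronic acid | OB(O)c1ccc(OCc2ccccc2)cc1 | starting material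
9 | (2R)-7,8-bis(benzyloxy)-2-[4-(benzyloxy)phenyl]-6-bromo-2,3-dihydro-4H-chromen-4-one | Brc1cc2c(c(OCc3ccccc3)c1OCc1ccccc1)O[C@@H](c1ccc(OCc3ccccc3)cc1)CC2=O | intermediate
10 | (2R,4R)-7,8-bis(benzyloxy)-2-[4-(benzyloxy)phenyl]-6-bromo-3,4-dihydro-2H-chromen-4-ol (2,4-cis) | Brc1cc2c(c(OCc3ccccc3)c1OCc1ccccc1)O[C@@H](c1ccc(OCc3ccccc3)cc1)C[C@H]2O | intermediate
11 | (2R)-7,8-bis(benzyloxy)-2-[4-(benzyloxy)phenyl]-6-bromo-2H-chromene | Brc1cc2c(c(OCc3ccccc3)c1OCc1ccccc1)O[C@@H](c1ccc(OCc3ccccc3)cc1)C=C2 | intermediate
12 | (2S,3R,4R)-7,8-bis(benzyloxy)-2-[4-(benzyloxy)phenyl]-6-bromo-3,4-dihydro-2H-chromene-3,4-diol (2,3-trans-3,4-cis) | Brc1cc2c(c(OCc3ccccc3)c1OCc1ccccc1)O[C@@H](c1ccc(OCc3ccccc3)cc1)[C@H](O)[C@@H]2O | intermediate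
13 | 3,4-O-isopropylidene acetal (acetonide) of 12 | Brc1cc2c(c(OCc3ccccc3)c1OCc1ccccc1)O[C@@H](c1ccc(OCc3ccccc3)cc1)[C@@H]1OC(C)(C)O[C@H]21 | intermediate
14 | 4-(benzyloxy)benzaldehyde | O=Cc1ccc(OCc2ccccc2)cc1 | starting material
15 | methyl (2Z)-3-[4-(benzyloxy)phenyl]prop-2-enoate | COC(=O)/C=C\c1ccc(OCc2ccccc2)cc1 | intermediate
16 | methyl (2S,3S)-3-[4-(benzyloxy)phenyl]oxirane-2-carboxylate (cis) | O(Cc1ccccc1)c1ccc(cc1)[C@@H]1O[C@@H]1C(=O)OC | intermediate
17 | (2S,3S)-3-[4-(benzyloxy)phenyl]oxirane-2-carbaldehyde (cis) | O(Cc1ccccc1)c1ccc(cc1)[C@@H]1O[C@@H]1C=O | intermediate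
18 | aryllithium: 13 with Li in place of Br at C6 | [Li]c1cc2c(c(OCc3ccccc3)c1OCc1ccccc1)O[C@@H](c1ccc(OCc3ccccc3)cc1)[C@@H]1OC(C)(C)O[C@H]21 | intermediate
19 | lithium alkoxide of the epoxy carbinol from 18 and 17 (both carbinol epimers) | O(Cc1ccccc1)c1ccc(cc1)[C@@H]1O[C@@H]1C(O[Li])c1cc2c(c(OCc3ccccc3)c1OCc1ccccc1)O[C@@H](c1ccc(OCc3ccccc3)cc1)[C@@H]1OC(C)(C)O[C@H]21 | intermediate
20 | cis-epoxy methyl ether: lower-unit acetonide carrying at C6 the group CH(OMe)-[cis-3-(4-benzyloxyphenyl)oxiran-2-yl]; epoxide carbons as in 17, both epimers at the methoxy carbon | O(Cc1ccccc1)c1ccc(cc1)[C@@H]1O[C@@H]1C(OC)c1cc2c(c(OCc3ccccc3)c1OCc1ccccc1)O[C@@H](c1ccc(OCc3ccccc3)cc1)[C@@H]1OC(C)(C)O[C@H]21 | intermediate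
21 | aryl ether alcohol from epoxide opening: 1-(4-benzyloxyphenyl)-1-(2,2-diphenyl-1,3-benzodioxol-4-yloxy)-3-methoxy-3-(lower-unit C6 aryl)propan-2-ol, C1 and C2 configured as C2 and C3 of the upper unit of 24, both epimers at C3 | O(Cc1ccccc1)c1ccc(cc1)[C@@H](Oc1cccc2OC(c3ccccc3)(c3ccccc3)Oc12)[C@H](O)C(OC)c1cc2c(c(OCc3ccccc3)c1OCc1ccccc1)O[C@@H](c1ccc(OCc3ccccc3)cc1)[C@@H]1OC(C)(C)O[C@H]21 | intermediate
22 | fully protected biflavanoid: upper 2,3-cis-3,4-trans 4-arylflavan-3-ol (4'-OBn, 7,8-O-CPh2) bonded at C4 to C6 of the lower 2,3-trans-3,4-cis flavan-3,4-diol acetonide (7,8,4'-tri-OBn); stereocentres as in 24 | c1ccccc1COc1ccc(cc1)[C@H]1Oc2c(ccc3OC(c4ccccc4)(c4ccccc4)Oc23)[C@H](c2cc3c(c(OCc4ccccc4)c2OCc2ccccc2)O[C@@H](c2ccc(OCc4ccccc4)cc2)[C@@H]2OC(C)(C)O[C@H]32)[C@H]1O | intermediate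
23 | 22 with the lower-unit 3,4-diol free | c1ccccc1COc1ccc(cc1)[C@H]1Oc2c(ccc3OC(c4ccccc4)(c4ccccc4)Oc23)[C@H](c2cc3c(c(OCc4ccccc4)c2OCc2ccccc2)O[C@@H](c2ccc(OCc4ccccc4)cc2)[C@H](O)[C@@H]3O)[C@H]1O | intermediate
24 | (2R,3R,4S)-2-(4-hydroxyphenyl)-4-[(2S,3R,4R)-3,4,7,8-tetrahydroxy-2-(4-hydroxyphenyl)-3,4-dihydro-2H-chromen-6-yl]-3,4-dihydro-2H-chromene-3,7,8-triol | Oc1ccc([C@H]2Oc3c(ccc(O)c3O)[C@H](c3cc4c(c(O)c3O)O[C@@H](c3ccc(O)cc3)[C@H](O)[C@@H]4O)[C@H]2O)cc1 | target

**Count and risks**

Total step count: 16. Longest linear sequence: 12 steps (steps 2 to 9, then 13 to 16).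

Steps most likely to fail:

Step 14 (Proposed new method). What may go wrong:
- slow or misdirected epoxide opening;
- hydride shift of the benzylic cation next to the free 3-hydroxyl;
- competing ionisation of the acetonide or of the new benzylic aryl ether;
- poor facial selectivity in the ring closure.

The fallback uses known chemistry and attaches the lower unit last, in the biomimetic sense. It sets out from 2, 17 and 13 and comes back at 22. The bromomagnesium phenoxide of 2 (EtMgBr, toluene/CH2Cl2) is hydroxyalkylated at its ortho carbon by aldehyde 17 (magnesium phenoxide-directed ortho-hydroxyalkylation) to give the epoxy salicyl alcohol F1. Mild base (K2CO3, MeOH) then lets the phenoxide open the aryl epoxide at its benzylic carbon with inversion (6-endo closure), giving the protected 2,3-cis-flavan-3,4-diol F2. In parallel 13 is debrominated (n-BuLi, then MeOH) to the nucleophilic lower unit F3. F2 and F3 are condensed with TMSOTf in CH2Cl2 at −40 °C, the classical flavan-3,4-diol arylation, which for 2,3-cis electrophiles is known to give the 3,4-trans product. Attack at C6 of F3 (para to the ring oxygen) is expected, and this returns 22.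

Step 16. What may go wrong: hydrogenolysis of the benzylic C4 hydroxyl of the lower unit on the catalyst, or air oxidation of the freed pyrogallol rings. The fallback sets out from 22 and comes back at 24 and reverses the unmasking logic, so that the benzylic oxygen is never a free alcohol on the catalyst. 22 is hydrogenolysed with the acetonide still in place (H2, Pd(OH)2/C, THF/MeOH) to the hexaphenol acetonide F4. The acetonide is then removed last with dilute aqueous AcOH at room temperature under argon to give 24.

Step 5. What may go wrong: low conversion or low enantioselectivity with the hindered, electron-rich chromone, or cross-coupling at the aryl bromide if zerovalent palladium forms. The fallback sets out from 5 and 14 and comes back at 10, replacing the asymmetric C–C bond formation by a kinetic resolution. Claisen–Schmidt condensation of 5 with 14 (KOH, EtOH) gives the 2'-hydroxychalcone F5. Oxa-Michael cyclisation (NaOAc, EtOH, reflux) gives the racemic flavanone F6. Noyori-type asymmetric transfer hydrogenation with RuCl(p-cymene)[(R,R)-TsDPEN] in HCO2H/Et3N, run as a kinetic resolution, should reduce the (2R)-ketone to the cis alcohol 10 and leave the (2S)-flavanone, which is separated.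

Further compounds
F1 | step 14 | 5-{hydroxy[(2R,3S)-cis-3-(4-benzyloxyphenyl)oxiran-2-yl]methyl}-2,2-diphenyl-1,3-benzodioxol-4-ol (epoxide as in 17, both carbinol epimers) | O(Cc1ccccc1)c1ccc(cc1)[C@@H]1O[C@@H]1C(O)c1ccc2OC(c3ccccc3)(c3ccccc3)Oc2c1O
F2 | step 14 | (2R,3R)-2-[4-(benzyloxy)phenyl]-7,8-(diphenylmethylenedioxy)-3,4-dihydro-2H-chromene-3,4-diol (2,3-cis, both C4 epimers) | c1ccccc1COc1ccc(cc1)[C@H]1Oc2c(ccc3OC(c4ccccc4)(c4ccccc4)Oc23)C(O)[C@H]1O
F3 | step 14 | debrominated lower unit: 13 with H in place of Br | c1cc2c(c(OCc3ccccc3)c1OCc1ccccc1)O[C@@H](c1ccc(OCc3ccccc3)cc1)[C@@H]1OC(C)(C)O[C@H]21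
F4 | step 16 | hexaphenol acetonide: 24 with the lower-unit 3,4-diol as its isopropylidene acetal | Oc1ccc(cc1)[C@H]1Oc2c(ccc(O)c2O)[C@H](c2cc3c(c(O)c2O)O[C@@H](c2ccc(O)cc2)[C@@H]2OC(C)(C)O[C@H]32)[C@H]1O
F5 | step 5 | (E)-1-[3,4-bis(benzyloxy)-5-bromo-2-hydroxyphenyl]-3-[4-(benzyloxy)phenyl]prop-2-en-1-one | O=C(/C=C/c1ccc(OCc2ccccc2)cc1)c1cc(Br)c(OCc2ccccc2)c(OCc2ccccc2)c1O
F6 | step 5 | racemic 7,8-bis(benzyloxy)-2-[4-(benzyloxy)phenyl]-6-bromo-2,3-dihydro-4H-chromen-4-one | Brc1cc2c(c(OCc3ccccc3)c1OCc1ccccc1)OC(c1ccc(OCc3ccccc3)cc1)CC2=O
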